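The furan-2,5-dione ring is disconnected at its C2–C3 bond, between a carbonyl carbon and the ring carbon that carries the (E)-butenyl group. The ring is closed as a butenolide: iodine–lithium exchange on an acyclic (Z)-2-iodo-1,3-dienyl methyl carbonate gives an alkenyllithium that attacks the carbonate carbonyl in a 5-exo-trig acylation. The step exploits the tetrasubstituted endocyclic C3=C4 double bond, which holds C3 and the C5–O1 arm cis; this geometry is set by a hydroxyl-directed anti-carbomagnesiation of an enynol. The ring CH2 is later oxidised to the second carbonyl, and the triacid chain is attached by a Z-selective Horner–Wadsworth–Emmons reaction.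

Key step: step 9

Remark: the centres formed at the phosphorus-bearing carbon of 28 and 29, at the hemiorthoester carbon of 19 and at the peroxy-bearing carbon of 32 are not controlled; each becomes sp2 in the same or the next operation.

Step 1
Reactants: 1 (4R)-4-benzyl-1,3-oxazolidin-2-one; 2 butanoyl chloride
Product: 3 (4R)-4-benzyl-3-butanoyl-1,3-oxazolidin-2-one
Conditions: Et3N, 4-(dimethylamino)pyridine (cat.), CH2Cl2, 0 °C to rt
Reagents that add atoms: none
Why: N-acylation of the oxazolidinone (nucleophilic acyl substitution with acyl-transfer catalysis) should attach the chiral auxiliary to the four-carbon unit that supplies C6 to C8 and the ring-linking CH2 of the target.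

Step 2
Reactants: 3 (4R)-4-benzyl-3-butanoyl-1,3-oxazolidin-2-one; 4 benzyl chloromethyl ether
Product: 6 (4R)-4-benzyl-3-[(2S)-2-(benzyloxymethyl)butanoyl]-1,3-oxazolidin-2-one, via titanium enolate 5 (not isolated)
Conditions: TiCl4, i-Pr2NEt, CH2Cl2, 0 °C; then 4, 0 °C
Reagents that add atoms: none
Why: Evans alkylation: the chelated (Z)-titanium enolate should be alkylated by the oxocarbenium-like electrophile on the face opposite the benzyl group of the auxiliary, which sets the (2S) centre that becomes C6 of the target.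

Step 3
Reactants: 6 (4R)-4-benzyl-3-[(2S)-2-(benzyloxymethyl)butanoyl]-1,3-oxazolidin-2-one
Product: 7 (2R)-2-(benzyloxymethyl)butan-1-ol
Conditions: LiBH4, H2O (1 equiv), Et2O, 0 °C
Reagents that add atoms: none
Why: Reductive removal of the auxiliary (hydride reduction of the exocyclic imide carbonyl) should give the primary alcohol without touching the α-centre, whose descriptor changes to R only because the priorities change.

Step 4
Reactants: 7 (2R)-2-(benzyloxymethyl)butan-1-ol
Product: 8 benzyl (2S)-2-(bromomethyl)butyl ether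
Conditions: CBr4, PPh3, CH2Cl2, 0 °C
Reagents that add atoms: tetrabromomethane BrC(Br)(Br)Br
Why: Appel reaction: bromide should displace the alkoxyphosphonium group by SN2 at the primary carbon, one atom away from the stereocentre.

Step 5
Reactants: 9 (2E)-pent-2-enal
Product: 10 (3E)-1,1-dibromohexa-1,3-diene
Conditions: CBr4, PPh3, CH2Cl2, 0 °C
Reagents that add atoms: tetrabromomethane BrC(Br)(Br)Br
Why: Corey–Fuchs dibromo-olefination (Wittig reaction of Ph3P=CBr2) should add the carbon that becomes ring carbon C4 while the aldehyde carbon becomes C3 and the E alkene is untouched.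

Step 6
Reactants: 10 (3E)-1,1-dibromohexa-1,3-diene
Product: 12 (4E)-hept-4-en-2-yn-1-ol, via lithium acetylide 11 (not isolated)
Conditions: n-BuLi (2.1 equiv), THF, −78 °C to 0 °C; then (CH2O)n, −78 °C to rt
Reagents that add atoms: formaldehyde (from paraformaldehyde) C=O
Why: Second stage of the Corey–Fuchs sequence (bromine–lithium exchange, Fritsch–Buttenberg–Wiechell rearrangement, deprotonation) should give the enynyllithium, whose addition to formaldehyde installs the propargylic hydroxyl that later directs the carbometallation and becomes the ring oxygen.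

Step 7
Reactants: 8 benzyl (2S)-2-(bromomethyl)butyl ether; 12 (4E)-hept-4-en-2-yn-1-ol
Product: 16 (2Z,4E)-2-[(2R)-2-(benzyloxymethyl)butyl]-3-iodohepta-2,4-dien-1-ol, via Grignard reagent 13 (not isolated), via chloromagnesium alkoxide 14 (not isolated), via alkenylmagnesium alkoxide 15 (not isolated)
Conditions: 8, Mg, THF, rt; 12, MeMgCl (1.0 equiv), THF, 0 °C; combine with CuI (10 mol %), rt to 45 °C; then I2, −78 °C to 0 °C
Reagents that add atoms: iodine [I][I]
Why: Copper-catalysed anti-carbomagnesiation of a propargylic alcohol (alkoxide-directed carbometallation): the alkyl group should be delivered to the alkyne carbon next to CH2O while magnesium ends on the distal, butenyl-bearing carbon cis to CH2O in a five-membered chelate, so that iodinolysis with retention gives the 2Z iodide, and the stereocentre of 13 is not touched.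

Step 8
Reactants: 16 (2Z,4E)-2-[(2R)-2-(benzyloxymethyl)butyl]-3-iodohepta-2,4-dien-1-ol
Product: 17 (2Z,4E)-2-[(2R)-2-(benzyloxymethyl)butyl]-3-iodohepta-2,4-dien-1-yl methyl carbonate
Conditions: ClCO2Me, pyridine, CH2Cl2, 0 °C
Reagents that add atoms: methyl chloroformate COC(Cl)=O
Why: O-acylation of the allylic alcohol (nucleophilic acyl substitution) should tether the future lactone carbonyl carbon to the future ring oxygen.

Step 9
Reactants: 17 (2Z,4E)-2-[(2R)-2-(benzyloxymethyl)butyl]-3-iodohepta-2,4-dien-1-yl methyl carbonate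
Product: 20 4-[(2R)-2-(benzyloxymethyl)butyl]-3-[(1E)-but-1-en-1-yl]furan-2(5H)-one, via alkenyllithium 18 (not isolated), via lithium hemiorthoester alkoxide 19 (not isolated)
Conditions: t-BuLi (2.05 equiv), THF–Et2O–pentane (4:1:1), −100 °C to −78 °C; then AcOH, −78 °C to rt
Reagents that add atoms: none
Why: Iodine–lithium exchange, which at −100 °C should outrun addition of t-BuLi to a carbonate, gives the alkenyllithium 18, whose butenyl-bearing carbanionic carbon adds to the carbonate carbonyl held cis on the tetrasubstituted alkene to give 19, and the acidic quench expels methanol to leave the butenolide. The closest known reaction type is the Parham cyclisation, that is halogen–lithium exchange followed by intramolecular acylation of an aryl- or alkenyllithium by a tethered carbamate, carbonate or ester. The five-membered ring closes in the 5-exo-trig mode, with the new C–C bond in the ring and the carbonyl oxygen exocyclic. No stereocentre is created, and the existing centre is neither acidic nor adjacent to the carbanion. The step needs chemoselectivity (exchange before carbonyl attack, secured by the temperature and the high exchange rate of an alkenyl iodide) and retention of the alkene geometry (alkenyllithiums are configurationally stable at −78 °C); no other closure competes because the carbonate carbon is the only electrophile within reach and no leaving group sits β to lithium.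

Step 10
Reactants: 20 4-[(2R)-2-(benzyloxymethyl)butyl]-3-[(1E)-but-1-en-1-yl]furan-2(5H)-one
Product: 21 3-[(1E)-but-1-en-1-yl]-4-[(2R)-2-(hydroxymethyl)butyl]furan-2(5H)-one
Conditions: BCl3, C6HMe5, CH2Cl2, −78 °C; then MeOH
Reagents that add atoms: none
Why: Lewis-acid debenzylation with pentamethylbenzene as benzyl-cation scavenger (Friedel–Crafts capture) should cleave the ether without hydrogen, so the diene and the ring alkene survive.

Step 11
Reactants: 21 3-[(1E)-but-1-en-1-yl]-4-[(2R)-2-(hydroxymethyl)butyl]furan-2(5H)-one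
Product: 22 (2R)-2-({4-[(1E)-but-1-en-1-yl]-5-oxo-2,5-dihydrofuran-3-yl}methyl)butanal
Conditions: Dess–Martin periodinane, NaHCO3, CH2Cl2, 0 °C to rt
Reagents that add atoms: none
Why: Dess–Martin oxidation under buffered, non-basic conditions should give the α-branched aldehyde without epimerisation, and it is used at once.

Step 12
Reactants: 23 (2R)-5-oxotetrahydrofuran-2-carboxylic acid
Product: 24 dimethyl (2R)-2-hydroxypentanedioate
Conditions: MeOH, acetyl chloride (cat.), rt; then NaHCO3
Reagents that add atoms: methanol CO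
Why: Acid-catalysed lactone methanolysis and Fischer esterification in excess methanol should give the open hydroxy diester, and the C–O bond at the stereocentre is not broken.

Step 13
Reactants: 24 dimethyl (2R)-2-hydroxypentanedioate
Product: 25 dimethyl (2R)-2-[(trifluoromethylsulfonyl)oxy]pentanedioate
Conditions: Tf2O, 2,6-lutidine, CH2Cl2, −78 °C
Reagents that add atoms: trifluoromethanesulfonic anhydride FC(F)(F)S(=O)(=O)OS(=O)(=O)C(F)(F)F
Why: O-sulfonylation of the α-hydroxy ester with retention should give a secondary triflate reactive enough for clean SN2 displacement by a stabilised carbanion.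

Step 14
Reactants: 25 dimethyl (2R)-2-[(trifluoromethylsulfonyl)oxy]pentanedioate; 26 methyl [bis(2,2,2-trifluoroethoxy)phosphoryl]acetate
Product: 28 trimethyl (2S)-1-[bis(2,2,2-trifluoroethoxy)phosphoryl]butane-1,2,4-tricarboxylate, via sodium phosphonoacetate 27 (not isolated)
Conditions: 26 (1.3 equiv), NaH, THF, 0 °C; then 25, −40 °C to 0 °C
Reagents that add atoms: none
Why: SN2 alkylation of the phosphonoacetate carbanion by the α-triflyloxy ester should proceed with inversion and so set the centre that becomes C3 (R) of the target (the descriptor reads S here only because phosphorus raises the priority of the neighbouring carbon).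

Step 15
Reactants: 22 (2R)-2-({4-[(1E)-but-1-en-1-yl]-5-oxo-2,5-dihydrofuran-3-yl}methyl)butanal; 28 trimethyl (2S)-1-[bis(2,2,2-trifluoroethoxy)phosphoryl]butane-1,2,4-tricarboxylate
Product: 30 trimethyl (3R,4Z,6R)-6-({4-[(1E)-but-1-en-1-yl]-5-oxo-2,5-dihydrofuran-3-yl}methyl)oct-4-ene-1,3,4-tricarboxylate, via potassium phosphonate carbanion 29 (not isolated)
Conditions: 28 (1.2 equiv), KN(SiMe3)2, 18-crown-6, THF, −78 °C; then 22, −78 °C
Reagents that add atoms: none
Why: Still–Gennari variant of the Horner–Wadsworth–Emmons reaction: fast, irreversible collapse of the kinetic adduct of the bis(trifluoroethyl) phosphonate should place the aldehyde-derived carbon cis to the ester (4Z), a preference reinforced by the branched α-substituent, while the pre-formed weakly basic carbanion leaves both stereocentres untouched.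

Step 16
Reactants: 30 trimethyl (3R,4Z,6R)-6-({4-[(1E)-but-1-en-1-yl]-5-oxo-2,5-dihydrofuran-3-yl}methyl)oct-4-ene-1,3,4-tricarboxylate
Product: 33 trimethyl (3R,4Z,6R)-6-({4-[(1E)-but-1-en-1-yl]-2,5-dioxo-2,5-dihydrofuran-3-yl}methyl)oct-4-ene-1,3,4-tricarboxylate, via silyloxyfuran 31 (not isolated), via silyl peroxide 32 (not isolated)
Conditions: TBSOTf, Et3N, CH2Cl2, 0 °C; then O2, tetraphenylporphyrin (cat.), hν, CH2Cl2, −78 °C; then Et3N, −78 °C to 0 °C
Reagents that add atoms: oxygen O=O
Why: Soft enolisation of the butenolide to the aromatic 2-silyloxyfuran, [4+2] cycloaddition of singlet oxygen with silyl shift to the 5-silylperoxy butenolide and Kornblum–DeLaMare elimination of silanol should raise the ring CH2 to the second carbonyl, the electron-rich furan reacting far faster than the electron-poor alkenes and the simple ester α-positions staying unenolised.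

Step 17
Reactants: 33 trimethyl (3R,4Z,6R)-6-({4-[(1E)-but-1-en-1-yl]-2,5-dioxo-2,5-dihydrofuran-3-yl}methyl)oct-4-ene-1,3,4-tricarboxylate
Product: 34 (3R,4Z,6R)-6-({4-[(1E)-but-1-en-1-yl]-2,5-dioxo-2,5-dihydrofuran-3-yl}methyl)oct-4-ene-1,3,4-tricarboxylic acid
Conditions: Me3SnOH, 1,2-dichloroethane, 80 °C; then aq. HCl, EtOAc
Reagents that add atoms: trimethyltin hydroxide C[Sn](C)(C)O
Why: Near-neutral ester hydrolysis with Me3SnOH should cleave the three methyl esters without epimerising C3 or moving the alkylidene double bond, and the transiently opened anhydride should close again on acidification as dialkylmaleic acids do.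

Compound list
1 | (4R)-4-benzyl-1,3-oxazolidin-2-one | O=C1N[C@H](Cc2ccccc2)CO1 | starting material
2 | butanoyl chloride | CCCC(Cl)=O | starting material
3 | (4R)-4-benzyl-3-butanoyl-1,3-oxazolidin-2-one | CCCC(=O)N1[C@H](Cc2ccccc2)COC1=O | intermediate
4 | benzyl chloromethyl ether | ClCOCc1ccccc1 | starting material
5 | trichlorotitanium (Z)-enolate of 3 | CC/C=C(\O[Ti](Cl)(Cl)Cl)N1[C@H](Cc2ccccc2)COC1=O | intermediate
6 | (4R)-4-benzyl-3-[(2S)-2-(benzyloxymethyl)butanoyl]-1,3-oxazolidin-2-one | CC[C@@H](COCc1ccccc1)C(=O)N1[C@H](Cc2ccccc2)COC1=O | intermediate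
7 | (2R)-2-(benzyloxymethyl)butan-1-ol | CC[C@@H](COCc1ccccc1)CO | intermediate
8 | benzyl (2S)-2-(bromomethyl)butyl ether | CC[C@@H](COCc1ccccc1)CBr | intermediate
9 | (2E)-pent-2-enal | CC/C=C/C=O | starting material
10 | (3E)-1,1-dibromohexa-1,3-diene | CC/C=C/C=C(Br)Br | intermediate
11 | lithium (3E)-hex-3-en-1-yn-1-ide | CC/C=C/C#C[Li] | intermediate
12 | (4E)-hept-4-en-2-yn-1-ol | CC/C=C/C#CCO | intermediate
13 | [(2S)-2-(benzyloxymethyl)butyl]magnesium bromide | CC[C@@H](COCc1ccccc1)C[Mg]Br | intermediate
14 | chloromagnesium (4E)-hept-4-en-2-yn-1-olate | CC/C=C/C#CCO[Mg]Cl | intermediate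
15 | chloromagnesium (2Z,4E)-2-[(2R)-2-(benzyloxymethyl)butyl]-3-(bromomagnesio)hepta-2,4-dien-1-olate (Mg on C3 cis to the CH2O arm) | Cl[Mg]OC/C(C[C@@H](CC)COCc1ccccc1)=C(\[Mg]Br)/C=C/CC | intermediate
16 | (2Z,4E)-2-[(2R)-2-(benzyloxymethyl)butyl]-3-iodohepta-2,4-dien-1-ol | OC/C(C[C@@H](CC)COCc1ccccc1)=C(\I)/C=C/CC | intermediate
17 | (2Z,4E)-2-[(2R)-2-(benzyloxymethyl)butyl]-3-iodohepta-2,4-dien-1-yl methyl carbonate | COC(=O)OC/C(C[C@@H](CC)COCc1ccccc1)=C(\I)/C=C/CC | intermediate
18 | alkenyllithium from 17: [(2E,4E)-2-[(2R)-2-(benzyloxymethyl)butyl]-1-(methoxycarbonyloxy)hepta-2,4-dien-3-yl]lithium (Li in the place of I, cis to the CH2O arm) | COC(=O)OC/C(C[C@@H](CC)COCc1ccccc1)=C(\[Li])/C=C/CC | intermediate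
19 | lithium 4-[(2R)-2-(benzyloxymethyl)butyl]-3-[(1E)-but-1-en-1-yl]-2-methoxy-2,5-dihydrofuran-2-olate (both epimers at C2) | CC/C=C/C1=C(C[C@@H](CC)COCc2ccccc2)COC1(OC)O[Li] | intermediate
20 | 4-[(2R)-2-(benzyloxymethyl)butyl]-3-[(1E)-but-1-en-1-yl]furan-2(5H)-one | CC/C=C/C1=C(C[C@@H](CC)COCc2ccccc2)COC1=O | intermediate
21 | 3-[(1E)-but-1-en-1-yl]-4-[(2R)-2-(hydroxymethyl)butyl]furan-2(5H)-one | CC/C=C/C1=C(C[C@@H](CC)CO)COC1=O | intermediate
22 | (2R)-2-({4-[(1E)-but-1-en-1-yl]-5-oxo-2,5-dihydrofuran-3-yl}methyl)butanal | CC/C=C/C1=C(C[C@@H](CC)C=O)COC1=O | intermediate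
23 | (2R)-5-oxotetrahydrofuran-2-carboxylic acid | O=C1CC[C@H](C(=O)O)O1 | starting material
24 | dimethyl (2R)-2-hydroxypentanedioate | COC(=O)CC[C@@H](O)C(=O)OC | intermediate
25 | dimethyl (2R)-2-[(trifluoromethylsulfonyl)oxy]pentanedioate | COC(=O)CC[C@@H](OS(=O)(=O)C(F)(F)F)C(=O)OC | intermediate
26 | methyl [bis(2,2,2-trifluoroethoxy)phosphoryl]acetate | COC(=O)CP(=O)(OCC(F)(F)F)OCC(F)(F)F | starting material
27 | sodium salt of 26 (carbanion at the CH between P and ester) | [Na+].COC(=O)[CH-]P(=O)(OCC(F)(F)F)OCC(F)(F)F | intermediate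
28 | trimethyl (2S)-1-[bis(2,2,2-trifluoroethoxy)phosphoryl]butane-1,2,4-tricarboxylate (both epimers at C1) | COC(=O)CC[C@H](C(C(=O)OC)P(=O)(OCC(F)(F)F)OCC(F)(F)F)C(=O)OC | intermediate
29 | potassium salt of 28 (carbanion at C1) | [K+].COC(=O)CC[C@H]([C-](C(=O)OC)P(=O)(OCC(F)(F)F)OCC(F)(F)F)C(=O)OC | intermediate
30 | trimethyl (3R,4Z,6R)-6-({4-[(1E)-but-1-en-1-yl]-5-oxo-2,5-dihydrofuran-3-yl}methyl)oct-4-ene-1,3,4-tricarboxylate | CC/C=C/C1=C(C[C@H](/C=C(\C(=O)OC)[C@@H](CCC(=O)OC)C(=O)OC)CC)COC1=O | intermediate
31 | 2-(tert-butyldimethylsilyloxy)furan derived from 30 (furan O1, C2 OSi, C3 (E)-butenyl, C4 side chain, C5 H) | CC/C=C/c1c(C[C@H](/C=C(\C(=O)OC)[C@@H](CCC(=O)OC)C(=O)OC)CC)coc1O[Si](C)(C)C(C)(C)C | intermediate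
32 | 5-(tert-butyldimethylsilylperoxy)furan-2(5H)-one derived from 31 (both epimers at C5) | CC/C=C/C1=C(C[C@H](/C=C(\C(=O)OC)[C@@H](CCC(=O)OC)C(=O)OC)CC)C(OO[Si](C)(C)C(C)(C)C)OC1=O | intermediate
33 | trimethyl (3R,4Z,6R)-6-({4-[(1E)-but-1-en-1-yl]-2,5-dioxo-2,5-dihydrofuran-3-yl}methyl)oct-4-ene-1,3,4-tricarboxylate | CC/C=C/C1=C(C[C@H](/C=C(\C(=O)OC)[C@@H](CCC(=O)OC)C(=O)OC)CC)C(=O)OC1=O | intermediate
34 | (3R,4Z,6R)-6-({4-[(1E)-but-1-en-1-yl]-2,5-dioxo-2,5-dihydrofuran-3-yl}methyl)oct-4-ene-1,3,4-tricarboxylic acid (CNP0256274.1) | CC/C=C/C1=C(C[C@H](/C=C(\C(=O)O)[C@@H](CCC(=O)O)C(=O)O)CC)C(=O)OC1=O | target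

Total step count: 17. Longest linear sequence: 12 steps (steps 1 to 4, 7 to 11, 15 to 17).

Steps most likely to fail

1. Step 7 (anti-carbomagnesiation). Transfer of the β-branched primary alkyl group to the alkoxide-bound alkyne may be slow. Conjugate addition across the enyne and premature protonation of the alkenylmagnesium may compete, eroding conversion and regiocontrol. The fallback sets out from 8 and comes back at 16; it makes the C–CH2 bond by enolate alkylation instead of carbometallation. Potassium methyl malonate would be acylated with (E)-pent-2-enoyl chloride (MgCl2, Et3N, MeCN) to give methyl (4E)-3-oxohept-4-enoate F1. C-alkylation of F1 with 8 (K2CO3, NaI, DMF, 50 °C) would give methyl (4E)-2-[(2R)-2-(benzyloxymethyl)butyl]-3-oxohept-4-enoate F2. Triflation of the chelated sodium enolate (NaH, then Tf2O, CH2Cl2, −78 °C) would give methyl (2Z,4E)-2-[(2R)-2-(benzyloxymethyl)butyl]-3-(trifluoromethylsulfonyloxy)hepta-2,4-dienoate F3. Stille stannylation with retention (Me6Sn2, Pd(PPh3)4, LiCl, THF, 60 °C) would give methyl (2Z,4E)-2-[(2R)-2-(benzyloxymethyl)butyl]-3-(trimethylstannyl)hepta-2,4-dienoate F4. Iododestannylation (I2, CH2Cl2, 0 °C) would give methyl (2Z,4E)-2-[(2R)-2-(benzyloxymethyl)butyl]-3-iodohepta-2,4-dienoate F5. Reduction of the ester with i-Bu2AlH (CH2Cl2, −78 °C) would then give 16.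

2. Step 9 (anionic ring closure). t-BuLi may add to the carbonate before the exchange, or the alkenyllithium may be protonated before it reaches the carbonyl, which would leave an open, de-iodinated chain. The fallback sets out from 16 and comes back at 20. The free iodo alcohol would undergo carbonylative lactonisation with PdCl2(PPh3)2 (5 mol %), CO (3 atm) and Et3N in THF at 50 °C. The C–I bond adds oxidatively to zerovalent palladium, CO inserts, and the cis hydroxyl captures the acylpalladium, so the carbonyl carbon then comes from CO. This fallback makes no new compound (F0).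

3. Step 16 (butenolide to anhydride). Singlet oxygen may react at the side-chain diene by ene reaction or cycloaddition, and the silyl peroxide may break down incompletely or unselectively. The fallback sets out from 30 and comes back at 33; it uses oxygen-atom transfer instead of photo-oxygenation. The silyloxyfuran 31, made as in step 16, would be epoxidised with dimethyldioxirane in acetone at −78 °C. Loss of the silyl group on work-up should give trimethyl (3R,4Z,6R)-6-({4-[(1E)-but-1-en-1-yl]-2-hydroxy-5-oxo-2,5-dihydrofuran-3-yl}methyl)oct-4-ene-1,3,4-tricarboxylate F6 as both epimers at the hydroxyl-bearing ring carbon. Dess–Martin periodinane (CH2Cl2, rt) would oxidise this lactol to 33.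

Further compounds
F1 | step 7 | methyl (4E)-3-oxohept-4-enoate | CC/C=C/C(=O)CC(=O)OC
F2 | step 7 | methyl (4E)-2-[(2R)-2-(benzyloxymethyl)butyl]-3-oxohept-4-enoate (both epimers at C2) | CC/C=C/C(=O)C(C[C@@H](CC)COCc1ccccc1)C(=O)OC
F3 | step 7 | methyl (2Z,4E)-2-[(2R)-2-(benzyloxymethyl)butyl]-3-(trifluoromethylsulfonyloxy)hepta-2,4-dienoate | COC(=O)/C(C[C@@H](CC)COCc1ccccc1)=C(\OS(=O)(=O)C(F)(F)F)/C=C/CC
F4 | step 7 | methyl (2Z,4E)-2-[(2R)-2-(benzyloxymethyl)butyl]-3-(trimethylstannyl)hepta-2,4-dienoate | COC(=O)/C(C[C@@H](CC)COCc1ccccc1)=C(\[Sn](C)(C)C)/C=C/CC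
F5 | step 7 | methyl (2Z,4E)-2-[(2R)-2-(benzyloxymethyl)butyl]-3-iodohepta-2,4-dienoate | COC(=O)/C(C[C@@H](CC)COCc1ccccc1)=C(\I)/C=C/CC
F0 | step 9 | none | none
F6 | step 16 | trimethyl (3R,4Z,6R)-6-({4-[(1E)-but-1-en-1-yl]-2-hydroxy-5-oxo-2,5-dihydrofuran-3-yl}methyl)oct-4-ene-1,3,4-tricarboxylate (both epimers at the ring carbinol carbon) | CC/C=C/C1=C(C[C@H](/C=C(\C(=O)OC)[C@@H](CCC(=O)OC)C(=O)OC)CC)C(O)OC1=O
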